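Alder, with 3 mM of capture agent, stands at 14% after 60.0 min, while elm, with 0.18 mM, stands at 31%, so we want a number that says how far capture agent lowers the end of the curve.

common to all: starting material 0.050 M; free catalyst 0.5 mol%
- elm: partner 1 equiv; capture agent 0.18 mM; run made earlier
- birch: partner 1 equiv; capture agent 0.92 mM; run made earlier
- alder: partner 1 equiv; capture agent 3 mM; run made earlier
- delta: partner 1.00 equiv; capture agent 0.250 mM; time 2.0 h
- gamma: partner 1.00 equiv; capture agent 1.00 mM; time 2.0 h
- zeta: partner 1.00 equiv; capture agent 4.00 mM; time 2.0 h
- epsilon: partner 1.00 equiv; capture agent 0.600 mM; time 2.0 h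
- beta: partner 1.00 equiv; capture agent 1.50 mM; time 2.0 h
- theta: partner 1.00 equiv; capture agent 2.00 mM; time 2.0 h

| run | time / min | product / % |
|---|---|---|
| elm | 12.0 | 13 |
| elm | 25.0 | 20 |
| elm | 40.0 | 26 |
| elm | 50.0 | 26 |
| elm | 60.0 | 31 |
| birch | 5.00 | 5 |
| birch | 15.0 | 13 |
| birch | 30.0 | 18 |
| birch | 40.0 | 20 |
| birch | 60.0 | 27 |
| alder | 5.00 | 0 |
| alder | 15.0 | 10 |
| alder | 30.0 | 12 |
| alder | 40.0 | 12 |
| alder | 60.0 | 14 |

(each reading ± 1.5 percentage points)



* the flasks put in order of amount of product, in percent of the starting material charged, best first, at 2.0 h (delta / gamma / zeta / epsilon / beta / theta)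
* the amount of product, in percent of the starting material charged of the flask you put first, at 2.0 h
* the amount of product, in percent of the starting material charged of the flask you put last, at 2.0 h

We suppose that capture agent and starting material compete for one working form of the catalyst, so that each bit of catalyst lost buys turnovers in proportion to S·c(starting material)/c(capture agent), where S is a selectivity factor. Where the catalyst is a small part of the capture agent, as in zeta with 0.250 mM against 4.00 mM, c(capture agent) stays near its charge and the rate integrates in closed form. Once the catalyst charge has been captured, the logarithm of c(starting material) charged over c(starting material) left equals the capture number N = S·c(free catalyst charged)/c(capture agent), which says how far the catalyst charge carries the starting material before capture has taken it, and the product share is 1 − exp(−N). Taking alder as finished, its last reading gives S = 1.81, a reading with the scatter of 1.5 percentage points in it, so zeta has N = 0.113 and we expect 10.7%.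

One number is not enough, however. Elm holds less capture agent than catalyst, 0.18 mM against 0.250 mM, so on our supposition its catalyst charge cannot be captured whole and N does not describe elm, although elm's readings bend too, with 13% in its first 12.0 min and a gain of 5 points in its last 20.0 min. We rank the flasks by rising capture agent, put delta first near elm's last reading of 31%, and put zeta last at 10.7%.

The forecast gives delta > epsilon > gamma > beta > theta > zeta, with 38% (33% to 45%) for the first flask and 12% (9.5% to 14.5%) for the last, both above our figures, on the ground that “Product therefore falls steadily as agent rises”.

The simulation gives delta > epsilon > gamma > beta > theta > zeta, with 32.5% for delta and 11.8% for zeta.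

    catalyst intermediate B ⇌ free catalyst + product (K = 0.0950 M, k = 0.266 s⁻¹)
    partner + free catalyst → catalyst intermediate A (k = 1.84 L mol⁻¹ s⁻¹)
    partner → decomposed reagent (k = 4.84 × 10⁻⁴ s⁻¹)
    starting material + catalyst intermediate A → catalyst intermediate B (k = 1.79 L mol⁻¹ s⁻¹)
    catalyst intermediate A + capture agent → trapped intermediate (k = 0.901 L mol⁻¹ s⁻¹)

Zeta ends at 11.8% against our 10.7%, with 98.2% of its catalyst as trapped intermediate, and S applied to theta gives 20.2% beside its 19.9%, although in theta 84.5% of the catalyst is trapped and 13.7% stands free, whereas N counts the whole charge as captured. Delta stops differently: at the start, partner passes into decomposed reagent faster than it reacts with free catalyst, by a ratio of 1.1, and partner is the limiting reagent, down to 0.399% of its charge at 2.00 h, while 69.6% of the catalyst stands free.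

(The numbers in the tables are calculated on assumed constants; scatter was added.)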